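**Plan**
Retrosynthesis: the acid goes back to a silyl-protected 2-substituted allyl alcohol. The C5–C1′ bond between ring and side chain is cut to a 5-iodo-3,6-dihydro-2H-pyran and a homofarnesyl borane made from (2E,6E)-farnesol. The O1–C6 bond of the ring is then cut to an open-chain β-hydroxyallene, and the allene to a terminal alkyne plus formaldehyde and, at C2–C3, to a 2-substituted acrolein plus a propargyl unit.
Enabling feature: in the dihydropyran, O1 sits on C2, two carbons (C3, C4) before the ring alkene C4=C5, and C6 is an unsubstituted CH2 on the chain-bearing C5. The unit O1–C6H2–C5(R)=C4H is what 6-endo attack of a β-hydroxyl on the CH2 terminus of a C4H=C5=C6H2 allene leaves when the central carbon C5 captures an electrophile (iodine, later exchanged for the chain).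
Forward order: aldehyde, asymmetric propargylation, allene, the only ring (iodoetherification), side chain by sp2–sp3 coupling, then deprotection and oxidation to the acrylic acid.
Stereochemistry: C2, the only stereocenter, comes from a chiral phosphoric acid-catalysed allenylboration and is not touched afterwards; both E alkenes of the chain come from farnesol.

Key step: step 5

Assumption: the (S)-configured phosphoric acid is taken to direct the allenyl group to the Si face of the aldehyde, by analogy with aryl and alkenyl aldehydes; if the sense proves opposite, the (R)-acid is used and nothing else changes.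

Step 1
Reactants: 1 2-methylenepropane-1,3-diol
Product: 2 2-{[(tert-butyldimethylsilyl)oxy]methyl}prop-2-en-1-ol
Conditions: NaH (1.0 equiv), THF, 0 °C; TBSCl (1.0 equiv), 0 °C to rt
Reagents that add atoms: tert-butyldimethylsilyl chloride, CC(C)(C)[Si](C)(C)Cl
Why: One equivalent of NaH gives the sparingly soluble monoalkoxide of the symmetrical diol, which should be silylated once (O-silylation, monoprotection of a symmetrical diol).

Step 2
Reactants: 2 2-{[(tert-butyldimethylsilyl)oxy]methyl}prop-2-en-1-ol
Product: 3 2-{[(tert-butyldimethylsilyl)oxy]methyl}prop-2-enal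
Conditions: MnO2 (excess), CH2Cl2, rt
Reagents that add atoms: none
Why: MnO2 should oxidise the allylic primary alcohol to the 2-substituted acrolein and leave the silyl ether alone (allylic alcohol oxidation).

Step 3
Reactants: 3 2-{[(tert-butyldimethylsilyl)oxy]methyl}prop-2-enal; 4 allenylboronic acid pinacol ester
Product: 6 (3S)-2-{[(tert-butyldimethylsilyl)oxy]methyl}hex-1-en-5-yn-3-ol, via pinacol borate ester 5 (not isolated)
Conditions: (S)-TRIP [(S)-3,3′-bis(2,4,6-triisopropylphenyl)-1,1′-binaphthyl-2,2′-diyl hydrogen phosphate] (5 mol%), 4 Å MS, toluene, −20 °C; aq. NaHCO3 work-up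
Reagents that add atoms: none
Why: Chiral phosphoric acid-catalysed allenylboration (asymmetric propargylation) runs through a closed six-membered SE2′ transition state in which the acid hydrogen-bonds to a boronate oxygen, so γ-attack should give only the homopropargylic connectivity and the (S)-acid is expected to direct attack to the Si face and set C2 as S.

Step 4
Reactants: 6 (3S)-2-{[(tert-butyldimethylsilyl)oxy]methyl}hex-1-en-5-yn-3-ol
Product: 7 (3S)-2-{[(tert-butyldimethylsilyl)oxy]methyl}hepta-1,5,6-trien-3-ol
Conditions: (CH2O)n, CuI (0.5 equiv), Cy2NH, 1,4-dioxane, reflux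
Reagents that add atoms: paraformaldehyde (formaldehyde), C=O
Why: Crabbé homologation: copper-mediated Mannich coupling of the terminal alkyne with formaldehyde and the amine gives a propargylic amine that should lose the imine by 1,5-hydride transfer to give the terminal allene, with free hydroxyl groups tolerated and the carbinol center untouched.

Step 5
Reactants: 7 (3S)-2-{[(tert-butyldimethylsilyl)oxy]methyl}hepta-1,5,6-trien-3-ol
Product: 8 (2S)-2-(3-{[tert-butyl(dimethyl)silyl]oxy}prop-1-en-2-yl)-5-iodo-3,6-dihydro-2H-pyran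
Conditions: NIS (1.2 equiv), Ph3PAuCl (5 mol%), AgBF4 (5 mol%), CH2Cl2, 0 °C to rt, dark
Reagents that add atoms: N-iodosuccinimide, O=C1CCC(=O)N1I
Why: The cationic monovalent gold complex binds the terminal C5=C6 π bond of the allene, the C2 hydroxyl adds anti to the unsubstituted terminus C6, and the σ-vinylgold formed at the former central carbon C5 is iodinated by NIS at that carbon, which frees the catalyst. The closest known reaction type is the gold-catalysed cycloisomerization of β-hydroxyallenes to 3,6-dihydro-2H-pyrans run in the presence of NIS, a 6-endo iodoalkoxylation of an allene. The one ring formed, the dihydropyran, closes in the 6-endo-trig mode. No stereocenter is created, and C2 from step 3 is a spectator whose C–O and C–H bonds are not broken. The step needs regioselectivity for O–C6 over O–C4 closure and chemoselectivity for the allene over the silyloxymethyl-substituted alkene. The first should follow from the strain of the alternative four-membered ring and the unhindered allene terminus, the second from the preference of the soft gold cation for the allene and from the absence of a nucleophile placed to trap an iodonium ion on the other alkene.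

Step 6
Reactants: 9 (2E,6E)-farnesol
Product: 10 (2E,6E)-farnesal
Conditions: MnO2 (excess), CH2Cl2, rt
Reagents that add atoms: none
Why: MnO2 oxidation of the allylic alcohol should stop at the enal and keep the 2E geometry (allylic alcohol oxidation).

Step 7
Reactants: 10 (2E,6E)-farnesal
Product: 11 (3E,7E)-4,8,12-trimethyltrideca-1,3,7,11-tetraene
Conditions: Ph3PCH3Br, KOtBu, THF, 0 °C; then 10, 0 °C to rt
Reagents that add atoms: methyltriphenylphosphonium bromide, C[P+](c1ccccc1)(c1ccccc1)c1ccccc1.[Br-]
Why: Wittig methylenation of the enal with the unstabilised ylide should give the terminal 1,3-diene without touching the trisubstituted alkenes.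

Step 8
Reactants: 11 (3E,7E)-4,8,12-trimethyltrideca-1,3,7,11-tetraene; 12 9-borabicyclo[3.3.1]nonane (9-BBN); 8 (2S)-2-(3-{[tert-butyl(dimethyl)silyl]oxy}prop-1-en-2-yl)-5-iodo-3,6-dihydro-2H-pyran
Product: 14 (2S)-2-(3-{[tert-butyl(dimethyl)silyl]oxy}prop-1-en-2-yl)-5-[(3E,7E)-4,8,12-trimethyltrideca-3,7,11-trien-1-yl]-3,6-dihydro-2H-pyran, via B-homofarnesyl-9-BBN 13 (not isolated)
Conditions: 11 (1.3 equiv), 12 (1.2 equiv), THF, 0 °C to rt; then 8, PdCl2(dppf) (5 mol%), AsPh3 (10 mol%), Cs2CO3, DMF/THF/H2O, rt
Reagents that add atoms: none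
Why: 9-BBN should hydroborate only the monosubstituted terminal double bond of the diene in the anti-Markovnikov sense, and the primary alkylborane should then couple with the alkenyl iodide at C5 without moving the ring alkene (B-alkyl Suzuki–Miyaura coupling), the borane being consumed before the iodide with its 1,1-disubstituted alkene is added.

Step 9
Reactants: 14 (2S)-2-(3-{[tert-butyl(dimethyl)silyl]oxy}prop-1-en-2-yl)-5-[(3E,7E)-4,8,12-trimethyltrideca-3,7,11-trien-1-yl]-3,6-dihydro-2H-pyran
Product: 15 2-{(2S)-5-[(3E,7E)-4,8,12-trimethyltrideca-3,7,11-trien-1-yl]-3,6-dihydro-2H-pyran-2-yl}prop-2-en-1-ol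
Conditions: TBAF, THF, 0 °C to rt
Reagents that add atoms: none
Why: Fluoride should cleave the silicon–oxygen bond of the primary TBS ether (desilylation) under conditions that leave the cyclic allyl ether and the polyene untouched.

Step 10
Reactants: 15 2-{(2S)-5-[(3E,7E)-4,8,12-trimethyltrideca-3,7,11-trien-1-yl]-3,6-dihydro-2H-pyran-2-yl}prop-2-en-1-ol
Product: 17 2-{(2S)-5-[(3E,7E)-4,8,12-trimethyltrideca-3,7,11-trien-1-yl]-3,6-dihydro-2H-pyran-2-yl}prop-2-enoic acid (CNP0171598.1), via enal 16 (not isolated)
Conditions: MnO2, CH2Cl2, rt; filter; then NaClO2, NaH2PO4, 2-methyl-2-butene (excess), t-BuOH/H2O, 0 °C to rt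
Reagents that add atoms: sodium chlorite, [Na+].[O-]Cl=O
Why: MnO2 should take the allylic alcohol to the 2-substituted acrolein and the Pinnick chlorite oxidation should take the crude enal to the acrylic acid, while 2-methyl-2-butene scavenges hypochlorous acid and so protects the trisubstituted alkenes, and no base is present that could epimerise C2.

**Compound list**
1 | 2-methylenepropane-1,3-diol | C=C(CO)CO | starting material
2 | 2-{[(tert-butyldimethylsilyl)oxy]methyl}prop-2-en-1-ol | C=C(CO)CO[Si](C)(C)C(C)(C)C | intermediate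
3 | 2-{[(tert-butyldimethylsilyl)oxy]methyl}prop-2-enal | C=C(C=O)CO[Si](C)(C)C(C)(C)C | intermediate
4 | allenylboronic acid pinacol ester | C=C=CB1OC(C)(C)C(C)(C)O1 | starting material
5 | pinacol borate ester of 6 (O-boryl ether) | C=C(CO[Si](C)(C)C(C)(C)C)[C@@H](OB1OC(C)(C)C(C)(C)O1)CC#C | intermediate
6 | (3S)-2-{[(tert-butyldimethylsilyl)oxy]methyl}hex-1-en-5-yn-3-ol | C=C(CO[Si](C)(C)C(C)(C)C)[C@@H](O)CC#C | intermediate
7 | (3S)-2-{[(tert-butyldimethylsilyl)oxy]methyl}hepta-1,5,6-trien-3-ol | C=C(CO[Si](C)(C)C(C)(C)C)[C@@H](O)CC=C=C | intermediate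
8 | (2S)-2-(3-{[tert-butyl(dimethyl)silyl]oxy}prop-1-en-2-yl)-5-iodo-3,6-dihydro-2H-pyran | C=C(CO[Si](C)(C)C(C)(C)C)[C@@H]1CC=C(I)CO1 | intermediate
9 | (2E,6E)-farnesol | CC(C)=CCC/C(C)=C/CC/C(C)=C/CO | starting material
10 | (2E,6E)-farnesal | CC(C)=CCC/C(C)=C/CC/C(C)=C/C=O | intermediate
11 | (3E,7E)-4,8,12-trimethyltrideca-1,3,7,11-tetraene | CC(C)=CCC/C(C)=C/CC/C(C)=C/C=C | intermediate
12 | 9-borabicyclo[3.3.1]nonane (9-BBN) | B1C2CCCC1CCC2 | starting material
13 | B-[(3E,7E)-4,8,12-trimethyltrideca-3,7,11-trien-1-yl]-9-BBN | CC(C)=CCC/C(C)=C/CC/C(C)=C/CCB1C2CCCC1CCC2 | intermediate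
14 | (2S)-2-(3-{[tert-butyl(dimethyl)silyl]oxy}prop-1-en-2-yl)-5-[(3E,7E)-4,8,12-trimethyltrideca-3,7,11-trien-1-yl]-3,6-dihydro-2H-pyran | C=C(CO[Si](C)(C)C(C)(C)C)[C@@H]1CC=C(CC/C=C(\C)CC/C=C(\C)CCC=C(C)C)CO1 | intermediate
15 | 2-{(2S)-5-[(3E,7E)-4,8,12-trimethyltrideca-3,7,11-trien-1-yl]-3,6-dihydro-2H-pyran-2-yl}prop-2-en-1-ol | C=C(CO)[C@@H]1CC=C(CC/C=C(\C)CC/C=C(\C)CCC=C(C)C)CO1 | intermediate
16 | 2-{(2S)-5-[(3E,7E)-4,8,12-trimethyltrideca-3,7,11-trien-1-yl]-3,6-dihydro-2H-pyran-2-yl}prop-2-enal | C=C(C=O)[C@@H]1CC=C(CC/C=C(\C)CC/C=C(\C)CCC=C(C)C)CO1 | intermediate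
17 | 2-{(2S)-5-[(3E,7E)-4,8,12-trimethyltrideca-3,7,11-trien-1-yl]-3,6-dihydro-2H-pyran-2-yl}prop-2-enoic acid | C=C(C(=O)O)[C@@H]1CC=C(CC/C=C(\C)CC/C=C(\C)CCC=C(C)C)CO1 | target

**Step count and risks**
Total step count: 10. Longest linear sequence: 8 steps (steps 1, 2, 3, 4, 5, 8, 9, 10).

Most likely to fail, riskiest first:

Step 5. What may go wrong: carbocyclisation by attack of the neighbouring 1,1-disubstituted alkene on the gold-activated allene, loss of gold by protonation before iodine capture, or iodination of the other alkene. The fallback closes the same O1–C6 bond by SN2 displacement on a preformed alkenyl iodide; it sets out from alkyne 6 and comes back at iodide 8. The dilithio derivative of 6 (n-BuLi, THF, −78 °C) would be hydroxymethylated with paraformaldehyde to give (5S)-6-{[(tert-butyldimethylsilyl)oxy]methyl}hept-6-en-2-yne-1,5-diol F1. Palladium-catalysed syn-hydrostannation (Bu3SnH, PdCl2(PPh3)2, THF), expected to place tin on the alkyne carbon next to the CH2OH group, would give (2E,5S)-6-{[(tert-butyldimethylsilyl)oxy]methyl}-2-(tributylstannyl)hepta-2,6-diene-1,5-diol F2. Iododestannylation (I2, CH2Cl2, 0 °C) with retention would give (2E,5S)-6-{[(tert-butyldimethylsilyl)oxy]methyl}-2-iodohepta-2,6-diene-1,5-diol F3, in which the CH2OH carbon and the carbinol chain are cis. Mitsunobu cyclodehydration (PPh3, DIAD, THF) should then activate the primary allylic hydroxyl, and the secondary hydroxyl should displace it (6-exo-tet) to give 8 with C2 unchanged.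

Step 8. What may go wrong: slow boron-to-palladium transmetalation of the alkylborane, with protodeiodination or ring-opening β-alkoxide elimination of the alkenylpalladium under aqueous base. The fallback is a base-free Negishi coupling; it sets out from borane 13 and iodide 8 and comes back at 14. Borane 13 would be oxidised (NaOH, H2O2) to (3E,7E)-4,8,12-trimethyltrideca-3,7,11-trien-1-ol F4. Appel iodination (PPh3, imidazole, I2, CH2Cl2) would give (3E,7E)-1-iodo-4,8,12-trimethyltrideca-3,7,11-triene F5. Zinc insertion (activated Zn, LiCl, THF) would give [(3E,7E)-4,8,12-trimethyltrideca-3,7,11-trien-1-yl]zinc iodide F6, which should couple with 8 under Pd(PPh3)4 catalysis in THF at rt (homoallylzinc–alkenyl iodide coupling) to give 14.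

Step 3. What may go wrong: insufficient facial selectivity with an α-branched enal, or partial transfer of the allenyl instead of the propargyl unit. The fallback replaces asymmetric catalysis by enzymatic kinetic resolution; it sets out from aldehyde 3 and comes back at alcohol 6. Barbier propargylation (propargyl bromide, Zn, THF/aq. NH4Cl) would give racemic 2-{[(tert-butyldimethylsilyl)oxy]methyl}hex-1-en-5-yn-3-ol F7. Lipase-catalysed acylation (Burkholderia cepacia lipase, vinyl acetate, MTBE, 30 °C) is expected, from the usual size rule for secondary alcohols, to acetylate the R enantiomer to (3R)-2-{[(tert-butyldimethylsilyl)oxy]methyl}hex-1-en-5-yn-3-yl acetate F8 and to leave the S alcohol 6, which is separated by chromatography.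

**Further compounds**
F1 | step 5 | (5S)-6-{[(tert-butyldimethylsilyl)oxy]methyl}hept-6-en-2-yne-1,5-diol | C=C(CO[Si](C)(C)C(C)(C)C)[C@@H](O)CC#CCO
F2 | step 5 | (2E,5S)-6-{[(tert-butyldimethylsilyl)oxy]methyl}-2-(tributylstannyl)hepta-2,6-diene-1,5-diol | C=C(CO[Si](C)(C)C(C)(C)C)[C@@H](O)C/C=C(\CO)[Sn](CCCC)(CCCC)CCCC
F3 | step 5 | (2E,5S)-6-{[(tert-butyldimethylsilyl)oxy]methyl}-2-iodohepta-2,6-diene-1,5-diol | C=C(CO[Si](C)(C)C(C)(C)C)[C@@H](O)C/C=C(\CO)I
F4 | step 8 | (3E,7E)-4,8,12-trimethyltrideca-3,7,11-trien-1-ol | CC(C)=CCC/C(C)=C/CC/C(C)=C/CCO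
F5 | step 8 | (3E,7E)-1-iodo-4,8,12-trimethyltrideca-3,7,11-triene | CC(C)=CCC/C(C)=C/CC/C(C)=C/CCI
F6 | step 8 | [(3E,7E)-4,8,12-trimethyltrideca-3,7,11-trien-1-yl]zinc iodide | CC(C)=CCC/C(C)=C/CC/C(C)=C/CC[Zn]I
F7 | step 3 | racemic 2-{[(tert-butyldimethylsilyl)oxy]methyl}hex-1-en-5-yn-3-ol | C=C(CO[Si](C)(C)C(C)(C)C)C(O)CC#C
F8 | step 3 | (3R)-2-{[(tert-butyldimethylsilyl)oxy]methyl}hex-1-en-5-yn-3-yl acetate | C=C(CO[Si](C)(C)C(C)(C)C)[C@H](OC(C)=O)CC#C
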